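**Plan**
1. Cuts: the C3–acyl bond; the C7 prenyl group (back to a 7-methylene); then ring B at C1–C8 (key step) and at C5–C6. This leads to (2R,3R)-2,3-epoxyneryl bromide (from nerol) and 1,5-dimethoxycyclohexa-1,4-diene (Birch product of 1,3-dimethoxybenzene).
2. Enabling feature: ring A (C1–C5, C9) is a 1,3,5-trioxygenated six-membered ring, i.e. a masked resorcinol. C5 lies between the oxygenated carbons C4 and C9, and C1 is the β-carbon of the C9 enol ether, so the two carbons flanking C9 can be bridged by a C6–C7–C8 unit whose C8 is the tertiary end of an epoxide.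
3. Forward order: ring A comes from the arene (Birch dearomatisation); C5 is alkylated with C6; ring B is closed last by Lewis-acid epoxide opening at C8 by C1, the C7 oxygen trapping C9 as a temporary 7,9-epoxy ketal.
4. Helpers and their removal: C2 is carried as CH2 (oxidised in step 6); O4/O9 as methyl enol ether/ketal (hydrolysed in step 12); the C7 oxygen is converted to ketone, then methylene, then prenyl.
5. Stereochemistry: Sharpless epoxidation of nerol fixes the absolute configuration; anti opening of the Z-epoxide sets C8; a chair transition state sets C1/C5; C7 is set last by exo-face hydroboration of the 7-methylene (prenyl endo, cis to the 8-methyl group).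

Key step: step 5

Remarks.
- Locants used throughout: C1/C5 are the bridgeheads, C2–C3–C4 the oxygenated bridge (C2 next to C1), C6–C7–C8 the carbon bridge (C8 quaternary, next to C1), C9 the one-carbon bridge. They are von Baeyer locants but not always the lowest set.
- "exo" at C7/C8 means on the face of ring B (C1, C5, C6, C7, C8, C9) turned away from the C2–C3–C4 bridge; "endo" means on the face turned toward it. In the target the 8-(4-methylpent-3-enyl) group is exo, and the 8-methyl and 7-prenyl groups are endo.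
- The enolised β-triketone is one compound in two rapidly exchanging tautomers (2-hydroxy-4-oxo as in the target SMILES, or 4-hydroxy-2-oxo).
- 1,3-Dimethoxybenzene, nerol and all reagents named are commercial.

**Step 1**
Reactants: 1 1,3-dimethoxybenzene
Product: 2 1,5-dimethoxycyclohexa-1,4-diene
Conditions: Na, NH3(l), t-BuOH, THF, −78 → −33 °C
Reagents that add atoms: none
Why: Birch reduction: the two methoxy groups stay on the surviving double bonds, so protonation occurs at C2 and C5 of the arene and gives the skipped 1,4-diene; no stereocenter is formed.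

**Step 2**
Reactants: 3 nerol
Product: 4 (2S,3R)-2,3-epoxynerol
Conditions: Ti(Oi-Pr)4 (cat.), L-(+)-diethyl tartrate (cat.), t-BuOOH, 4 Å MS, CH2Cl2, −20 °C
Reagents that add atoms: tert-butyl hydroperoxide, CC(C)(C)OO
Why: Katsuki–Sharpless asymmetric epoxidation of the Z-allylic alcohol: the titanium–L-(+)-tartrate complex should deliver oxygen to the enantioface that gives the (2S,3R)-epoxide, which fixes the absolute configuration of the later C7 and C8, while the remote alkene has no directing hydroxyl group and is left alone.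

**Step 3**
Reactants: 4 (2S,3R)-2,3-epoxynerol
Product: 5 (2R,3R)-2-(bromomethyl)-3-methyl-3-(4-methylpent-3-en-1-yl)oxirane
Conditions: CBr4, PPh3, 2,6-lutidine, CH2Cl2, 0 °C
Reagents that add atoms: carbon tetrabromide, BrC(Br)(Br)Br
Why: Appel reaction: bromide displaces the alkoxyphosphonium group at the primary carbon (SN2), the buffered medium spares the epoxide and no stereocenter is touched (the descriptor at C2 becomes R only because CH2Br outranks C3).

**Step 4**
Reactants: 2 1,5-dimethoxycyclohexa-1,4-diene; 5 (2R,3R)-2-(bromomethyl)-3-methyl-3-(4-methylpent-3-en-1-yl)oxirane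
Product: 7 (2S,3R)-2-[(2,6-dimethoxycyclohexa-2,5-dien-1-yl)methyl]-3-methyl-3-(4-methylpent-3-en-1-yl)oxirane, via dienyllithium 6 (not isolated)
Conditions: 2, t-BuLi, THF, −78 °C; then 5, −78 → −20 °C
Reagents that add atoms: none
Why: The hydrogen on the sp3 carbon between the two methoxy-bearing carbons is the most acidic one, the pentadienyl-type organolithium is alkylated at that carbon by SN2 at the primary bromide faster than the hindered trisubstituted epoxide is opened, and no stereocenter is formed because the two enol ether arms are identical.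

**Step 5**
Reactants: 7 (2S,3R)-2-[(2,6-dimethoxycyclohexa-2,5-dien-1-yl)methyl]-3-methyl-3-(4-methylpent-3-en-1-yl)oxirane
Product: 9 (1R,5R,7S,8R,9S)-4,9-dimethoxy-8-methyl-8-(4-methylpent-3-en-1-yl)-7,9-epoxybicyclo[3.3.1]non-3-ene, via silyloxy oxocarbenium triflate 8 (not isolated)
Conditions: TMSOTf, 2,6-lutidine, CH2Cl2, −78 °C
Reagents that add atoms: none
Why: TMSOTf silylates the epoxide oxygen and the β-carbon of one methyl enol ether (C1) opens the epoxide at the tertiary carbon C8 with inversion, after which the C7 silyl ether oxygen adds to the C9 oxocarbenium ion and TMSOTf is returned; the closest known reaction type is the Lewis-acid epoxide-opening (cation–olefin type) cyclisation of 6-alkylated 1,5-dimethoxycyclohexa-1,4-dienes to bicyclo[3.3.1]nonane ketals. Ring B closes in the 6-endo mode at the epoxide (both epoxide carbons end in the ring) and the oxolane ring of the ketal closes 5-exo-trig at the oxocarbenium carbon. C8 is controlled by the epoxide configuration through backside attack (the Z geometry from nerol puts the homoprenyl chain exo, on the face of the C7 oxygen, and the methyl group endo); C7 keeps the epoxide configuration (oxygen exo); C1 and C5 are controlled by the chair-like transition state in which the C7–O bond is equatorial and anti-periplanar to the forming C1–C8 bond, which selects one of the two diastereotopic enol ethers; C9 is fixed by the geometry of the oxygen bridge. The step needs regioselectivity for C8 over C7 (tertiary, cation-stabilising carbon and six- over five-membered ring), group selectivity between the two enol ethers (chair over boat) and chemoselectivity over the remote trisubstituted alkene (which could reach C8 only through a four- or strained five-membered ring), and 2,6-lutidine keeps the enol ethers from protonation.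

**Step 6**
Reactants: 9 (1R,5R,7S,8R,9S)-4,9-dimethoxy-8-methyl-8-(4-methylpent-3-en-1-yl)-7,9-epoxybicyclo[3.3.1]non-3-ene
Product: 10 4,9-dimethoxy-8-endo-methyl-8-exo-(4-methylpent-3-en-1-yl)-7,9-epoxybicyclo[3.3.1]non-3-en-2-one
Conditions: Pd(OH)2/C (cat.), t-BuOOH, Cs2CO3, CH2Cl2, 4 °C
Reagents that add atoms: tert-butyl hydroperoxide, CC(C)(C)OO
Why: Allylic C–H oxidation (Pd/t-BuOOH radical chain): the C2 methylene is the only allylic CH2 activated by an enol ether, the allylic bridgehead C5–H cannot give a planar allyl radical, and the product is the stable vinylogous ester; no stereocenter changes.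

**Step 7**
Reactants: 10 4,9-dimethoxy-8-endo-methyl-8-exo-(4-methylpent-3-en-1-yl)-7,9-epoxybicyclo[3.3.1]non-3-en-2-one
Product: 11 7-exo-hydroxy-4,9,9-trimethoxy-8-endo-methyl-8-exo-(4-methylpent-3-en-1-yl)bicyclo[3.3.1]non-3-en-2-one
Conditions: PPTS (cat.), MeOH, 40 °C
Reagents that add atoms: methanol, CO
Why: Acid-catalysed transketalisation: the strained 7,9-epoxy ketal (oxanorbornane unit, boat ring B) ionises at C9, methanol as solvent captures the oxocarbenium ion and the exo C7 hydroxyl is set free, while exchange at the vinylogous ester is degenerate in methanol and no stereocenter is touched.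

**Step 8**
Reactants: 11 7-exo-hydroxy-4,9,9-trimethoxy-8-endo-methyl-8-exo-(4-methylpent-3-en-1-yl)bicyclo[3.3.1]non-3-en-2-one
Product: 12 4,9,9-trimethoxy-8-endo-methyl-8-exo-(4-methylpent-3-en-1-yl)bicyclo[3.3.1]non-3-ene-2,7-dione
Conditions: Dess–Martin periodinane, NaHCO3, CH2Cl2, 0 → 23 °C
Reagents that add atoms: none
Why: Dess–Martin oxidation of the secondary alcohol under buffered conditions that spare ketal, enol ether and alkene; the C7 stereocenter is given up on purpose and is rebuilt in step 10.

**Step 9**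
Reactants: 12 4,9,9-trimethoxy-8-endo-methyl-8-exo-(4-methylpent-3-en-1-yl)bicyclo[3.3.1]non-3-ene-2,7-dione
Product: 13 4,9,9-trimethoxy-8-endo-methyl-7-methylidene-8-exo-(4-methylpent-3-en-1-yl)bicyclo[3.3.1]non-3-en-2-one
Conditions: Ph3PCH3Br, KOt-Bu, toluene, 0 → 70 °C
Reagents that add atoms: methyltriphenylphosphonium bromide, C[P+](c1ccccc1)(c1ccccc1)c1ccccc1.[Br-]
Why: Wittig methylenation with an excess of the small unstabilised ylide at elevated temperature (conditions used for hindered ketones); the vinylogous ester carbonyl is far less electrophilic and C9 is masked, so only C7 should react.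

**Step 10**
Reactants: 13 4,9,9-trimethoxy-8-endo-methyl-7-methylidene-8-exo-(4-methylpent-3-en-1-yl)bicyclo[3.3.1]non-3-en-2-one
Product: 15 4,9,9-trimethoxy-8-endo-methyl-7-endo-(3-methylbut-2-en-1-yl)-8-exo-(4-methylpent-3-en-1-yl)bicyclo[3.3.1]non-3-en-2-one, via B-alkyl-9-BBN borane 14 (not isolated)
Conditions: 9-BBN-H, THF, 23 → 50 °C; then Pd(dppf)Cl2 (cat.), K3PO4, H2O, Me2C=CHBr, DMF, 50 °C
Reagents that add atoms: 1-bromo-2-methylprop-1-ene, CC(C)=CBr
Why: Anti-Markovnikov hydroboration then B-alkyl Suzuki–Miyaura coupling: 9-BBN adds to the 1,1-disubstituted alkene much faster than to the trisubstituted one, hydrogen should reach C7 from the exo face because the endo face lies over C3 in the chair–chair form that the tetrahedral C9 ketal enforces, so the new CH2 group ends endo (cis to the 8-methyl group), and coupling with the vinyl bromide completes the prenyl group without touching C7.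

**Step 11**
Reactants: 15 4,9,9-trimethoxy-8-endo-methyl-7-endo-(3-methylbut-2-en-1-yl)-8-exo-(4-methylpent-3-en-1-yl)bicyclo[3.3.1]non-3-en-2-one
Product: 17 4,9,9-trimethoxy-8-endo-methyl-3-(2-methylpropanoyl)-7-endo-(3-methylbut-2-en-1-yl)-8-exo-(4-methylpent-3-en-1-yl)bicyclo[3.3.1]non-3-en-2-one, via C3-lithio enone 16 (not isolated)
Conditions: LiTMP, THF, −78 °C; then i-PrCOCl, −78 → 0 °C
Reagents that add atoms: 2-methylpropanoyl chloride, CC(C)C(Cl)=O
Why: Directed vinylic lithiation of the β-methoxy enone at C3 (the sp2 C–H between the carbonyl and the methoxy-bearing carbon, as practised on bicyclic vinylogous esters of this type) followed by C-acylation; the α-hydrogen at C1 is a bridgehead hydrogen that cannot enolise (Bredt) and no stereocenter is affected.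

**Step 12**
Reactants: 17 4,9,9-trimethoxy-8-endo-methyl-3-(2-methylpropanoyl)-7-endo-(3-methylbut-2-en-1-yl)-8-exo-(4-methylpent-3-en-1-yl)bicyclo[3.3.1]non-3-en-2-one
Product: 19 (1S,5S,7R,8S)-2-hydroxy-8-methyl-3-(2-methylpropanoyl)-7-(3-methylbut-2-en-1-yl)-8-(4-methylpent-3-en-1-yl)bicyclo[3.3.1]non-2-ene-4,9-dione, via methyl ether triketone 18 (not isolated)
Conditions: 1 M HCl, THF, 23 °C; then LiOH, H2O–dioxane, 60 °C; H3O+
Reagents that add atoms: water, O
Why: Aqueous acid hydrolyses the dimethyl ketal to the C9 ketone and hydroxide then displaces methoxide from C4 of the doubly activated vinylogous ester by addition–elimination, leaving the enolised β-triketone as its enolate until acidification; C1 and C5 are bridgeheads and C7/C8 are not enolisable, so no stereocenter can scramble.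

**Compound list**
1 | 1,3-dimethoxybenzene | COc1cccc(OC)c1 | starting material
2 | 1,5-dimethoxycyclohexa-1,4-diene | COC1=CCC=C(OC)C1 | intermediate
3 | nerol, (2Z)-3,7-dimethylocta-2,6-dien-1-ol | CC(C)=CCC/C(C)=C\CO | starting material
4 | (2S,3R)-2,3-epoxynerol, [(2S,3R)-3-methyl-3-(4-methylpent-3-en-1-yl)oxiran-2-yl]methanol | CC(C)=CCC[C@@]1(C)O[C@H]1CO | intermediate
5 | (2R,3R)-2-(bromomethyl)-3-methyl-3-(4-methylpent-3-en-1-yl)oxirane (same spatial arrangement as 4) | CC(C)=CCC[C@@]1(C)O[C@H]1CBr | intermediate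
6 | (2,6-dimethoxycyclohexa-2,5-dien-1-yl)lithium | [Li]C1C(OC)=CCC=C1OC | intermediate (not isolated)
7 | (2S,3R)-2-[(2,6-dimethoxycyclohexa-2,5-dien-1-yl)methyl]-3-methyl-3-(4-methylpent-3-en-1-yl)oxirane | CC(C)=CCC[C@@]1(C)O[C@H]1CC1C(OC)=CCC=C1OC | intermediate
8 | C9 O-methyl oxocarbenium triflate of 4-methoxy-8-endo-methyl-8-exo-(4-methylpent-3-en-1-yl)-7-exo-(trimethylsilyloxy)bicyclo[3.3.1]non-3-en-9-one | CC(C)=CCC[C@@]1(C)[C@@H](O[Si](C)(C)C)C[C@@H]2C(OC)=CC[C@H]1C2=[O+]C.[O-]S(=O)(=O)C(F)(F)F | intermediate (not isolated)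
9 | (1R,5R,7S,8R,9S)-4,9-dimethoxy-8-methyl-8-(4-methylpent-3-en-1-yl)-7,9-epoxybicyclo[3.3.1]non-3-ene (oxygen bridge and homoprenyl exo, 8-methyl endo) | CC(C)=CCC[C@@]1(C)[C@@H]3C[C@@H]2C(OC)=CC[C@H]1[C@]2(OC)O3 | intermediate
10 | 4,9-dimethoxy-8-endo-methyl-8-exo-(4-methylpent-3-en-1-yl)-7,9-epoxybicyclo[3.3.1]non-3-en-2-one (configuration as in 9) | CC(C)=CCC[C@@]1(C)[C@@H]3C[C@@H]2C(OC)=CC(=O)[C@H]1[C@]2(OC)O3 | intermediate
11 | 7-exo-hydroxy-4,9,9-trimethoxy-8-endo-methyl-8-exo-(4-methylpent-3-en-1-yl)bicyclo[3.3.1]non-3-en-2-one | CC(C)=CCC[C@@]1(C)[C@@H](O)C[C@@H]2C(OC)=CC(=O)[C@H]1C2(OC)OC | intermediate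
12 | 4,9,9-trimethoxy-8-endo-methyl-8-exo-(4-methylpent-3-en-1-yl)bicyclo[3.3.1]non-3-ene-2,7-dione | CC(C)=CCC[C@@]1(C)C(=O)C[C@@H]2C(OC)=CC(=O)[C@H]1C2(OC)OC | intermediate
13 | 4,9,9-trimethoxy-8-endo-methyl-7-methylidene-8-exo-(4-methylpent-3-en-1-yl)bicyclo[3.3.1]non-3-en-2-one | CC(C)=CCC[C@@]1(C)C(=C)C[C@@H]2C(OC)=CC(=O)[C@H]1C2(OC)OC | intermediate
14 | 7-endo-[(9-borabicyclo[3.3.1]nonan-9-yl)methyl]-4,9,9-trimethoxy-8-endo-methyl-8-exo-(4-methylpent-3-en-1-yl)bicyclo[3.3.1]non-3-en-2-one | CC(C)=CCC[C@@]1(C)[C@H](CB3C4CCCC3CCC4)C[C@@H]2C(OC)=CC(=O)[C@H]1C2(OC)OC | intermediate (not isolated)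
15 | 4,9,9-trimethoxy-8-endo-methyl-7-endo-(3-methylbut-2-en-1-yl)-8-exo-(4-methylpent-3-en-1-yl)bicyclo[3.3.1]non-3-en-2-one | CC(C)=CCC[C@@]1(C)[C@H](CC=C(C)C)C[C@@H]2C(OC)=CC(=O)[C@H]1C2(OC)OC | intermediate
16 | 3-lithio derivative of 15 | CC(C)=CCC[C@@]1(C)[C@H](CC=C(C)C)C[C@@H]2C(OC)=C([Li])C(=O)[C@H]1C2(OC)OC | intermediate (not isolated)
17 | 4,9,9-trimethoxy-8-endo-methyl-3-(2-methylpropanoyl)-7-endo-(3-methylbut-2-en-1-yl)-8-exo-(4-methylpent-3-en-1-yl)bicyclo[3.3.1]non-3-en-2-one | CC(C)=CCC[C@@]1(C)[C@H](CC=C(C)C)C[C@@H]2C(OC)=C(C(=O)C(C)C)C(=O)[C@H]1C2(OC)OC | intermediate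
18 | 4-methoxy-8-endo-methyl-3-(2-methylpropanoyl)-7-endo-(3-methylbut-2-en-1-yl)-8-exo-(4-methylpent-3-en-1-yl)bicyclo[3.3.1]non-3-ene-2,9-dione | CC(C)=CCC[C@@]1(C)[C@H](CC=C(C)C)C[C@@H]2C(OC)=C(C(=O)C(C)C)C(=O)[C@H]1C2=O | intermediate (not isolated)
19 | (1S,5S,7R,8S)-2-hydroxy-8-methyl-3-(2-methylpropanoyl)-7-(3-methylbut-2-en-1-yl)-8-(4-methylpent-3-en-1-yl)bicyclo[3.3.1]non-2-ene-4,9-dione (7-prenyl and 8-methyl endo, 8-homoprenyl exo; descriptors for the tautomer drawn) | CC(C)=CCC[C@@]1(C)[C@H](CC=C(C)C)C[C@@H]2C(=O)C(C(=O)C(C)C)=C(O)[C@H]1C2=O | target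

**Step count and risks**
Total step count: 12. Longest linear sequence: 11 steps (nerol 3 → 19; the arene branch 1 → 2 joins at step 4).

The three steps most likely to fail:

Step 10. Hydroboration of the 7-methylene next to the quaternary C8 may be slow with the bulky dialkylborane, so that reduction of the C2 carbonyl and loss of exo-face control (escape of ring B into a boat) intrude. The fallback sets out from 13. Rhodium-catalysed hydroformylation (Rh(acac)(CO)2, tris(2,4-di-tert-butylphenyl) phosphite, CO/H2, toluene, 60 °C) uses a small Rh–H that should add to the exo face, puts the formyl group on the terminal carbon and tolerates the carbonyl groups. It would give 2-[4,9,9-trimethoxy-8-endo-methyl-8-exo-(4-methylpent-3-en-1-yl)-2-oxobicyclo[3.3.1]non-3-en-7-endo-yl]acetaldehyde F1. Wittig reaction of this aldehyde with isopropylidenetriphenylphosphorane (i-PrPPh3I, n-BuLi, THF, −78 → 0 °C) comes back to the route at 15.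

Step 7. The ketal exchange is an equilibrium, and re-closure of the freed C7 hydroxyl onto C9 may hold the material back as the bridged ketal. The fallback sets out from 10. Silylative opening with TMSOTf (cat.) and methoxytrimethylsilane (CH2Cl2, −78 °C) caps the ring oxygen as it leaves C9 and transfers methoxide to C9. It would give 4,9,9-trimethoxy-8-endo-methyl-8-exo-(4-methylpent-3-en-1-yl)-7-exo-(trimethylsilyloxy)bicyclo[3.3.1]non-3-en-2-one F2, which cannot close again. Removal of the silyl group (K2CO3, MeOH, 0 °C) comes back to the route at 11.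

Step 9. Addition of the ylide to the C7 carbonyl, which is flanked by the quaternary C8 with its axial chain, may be slower than enolisation towards C6, so that the ketone is returned. The fallback sets out from 12 and uses this enolisation instead of carbonyl addition. KHMDS and PhNTf2 (THF, −78 °C) would give 4,9,9-trimethoxy-8-endo-methyl-8-exo-(4-methylpent-3-en-1-yl)-2-oxobicyclo[3.3.1]nona-3,6-dien-7-yl trifluoromethanesulfonate F3. Negishi coupling with (trimethylsilyl)methylzinc chloride (Pd(PPh3)4, THF, 40 °C) would give 4,9,9-trimethoxy-8-endo-methyl-8-exo-(4-methylpent-3-en-1-yl)-7-[(trimethylsilyl)methyl]bicyclo[3.3.1]nona-3,6-dien-2-one F4. Protodesilylation of this allylsilane (TsOH cat., MeOH–CH2Cl2, 0 °C; proton to C6, double bond to the exocyclic position) comes back to the route at 13.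

**Further compounds**
F1 | step 10 | 2-[4,9,9-trimethoxy-8-endo-methyl-8-exo-(4-methylpent-3-en-1-yl)-2-oxobicyclo[3.3.1]non-3-en-7-endo-yl]acetaldehyde | CC(C)=CCC[C@@]1(C)[C@H](CC=O)C[C@@H]2C(OC)=CC(=O)[C@H]1C2(OC)OC
F2 | step 7 | 4,9,9-trimethoxy-8-endo-methyl-8-exo-(4-methylpent-3-en-1-yl)-7-exo-(trimethylsilyloxy)bicyclo[3.3.1]non-3-en-2-one | CC(C)=CCC[C@@]1(C)[C@@H](O[Si](C)(C)C)C[C@@H]2C(OC)=CC(=O)[C@H]1C2(OC)OC
F3 | step 9 | 4,9,9-trimethoxy-8-endo-methyl-8-exo-(4-methylpent-3-en-1-yl)-2-oxobicyclo[3.3.1]nona-3,6-dien-7-yl trifluoromethanesulfonate | CC(C)=CCC[C@@]1(C)C(OS(=O)(=O)C(F)(F)F)=C[C@@H]2C(OC)=CC(=O)[C@H]1C2(OC)OC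
F4 | step 9 | 4,9,9-trimethoxy-8-endo-methyl-8-exo-(4-methylpent-3-en-1-yl)-7-[(trimethylsilyl)methyl]bicyclo[3.3.1]nona-3,6-dien-2-one | CC(C)=CCC[C@@]1(C)C(C[Si](C)(C)C)=C[C@@H]2C(OC)=CC(=O)[C@H]1C2(OC)OC
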